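**Assumption:** the diphosphates 15, 16 and 17 are drawn as free acids and handled as ammonium salts. Labdane numbers are used for every carbon, also in the open chain (C15 = carbinol carbon of 3, C16 = carbon of 9, C11–C12 = bond made in step 2).

## The problem

The target 25 is (13S)-9α,13;15,16-diepoxylabd-14-en-6β-yl acetate. It is a trans-fused decalin (ring A: C1–C5, C10; ring B: C5–C10) whose C9 is the spiro atom of a tetrahydrofuran (ring C: O, C9, C11, C12, C13). C13 is in turn the spiro atom of a 2,3-dihydrofuran (ring D: C13, C14, C15, O, C16).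

Five of the six stereocentres (C5, C6, C8, C9, C10) are contiguous on ring B, and C9 and C10 are adjacent fully substituted carbons. The sixth, C13, is a quaternary ether carbon separated from the decalin by C11 and C12. The ring B centres can steer one another (the axial C19 and C20 methyls shield the β face of C6), but none has a dependable hold on C13, so C13 needs a reagent-controlled step.

The C14=C15–O enol ether is the fragile group. Protonation at C14 lets the C9 oxygen leave C13, and ring D becomes an aromatic furan. Ring D must therefore be closed late, in a basic or neutral medium, with no acid or oxidant after it. The acetate sits on an axial alcohol that is 1,3-diaxial to two methyl groups, and C6 has no neighbouring function from which a chemical C–H oxidation could be directed.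

A short route is possible because all twenty skeletal carbons are those of a geranylgeranyl chain. The methine C8 (8β-H, 8α-methyl), the oxygen-bearing C9 and the quaternary C10 are the pattern left when a bicyclic C8 cation receives the hydrogen of C9 and C9 then captures water. Only the oxygens at C6 and C16 lie outside that pattern.

## Retrosynthesis

**25 to 24 (C6 O–acyl bond).** Acetylation under amine base is the one operation the enol ether tolerates without risk, so it is placed last. Leaving the 6β-hydroxyl free until then also means the C16 hydroxyl needs no protecting group. The forward step must acylate a hindered axial alcohol without acid.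

**24 to 23 (O–C15 bond of ring D).** The enol ether is traced to homopropargylic alcohol 23, to be closed by a molybdenum-catalysed cycloisomerisation. A lactol dehydration would need acid or an activating group. The isomerisation forms no by-product and runs in triethylamine. Alkynol 23 carries no acid-sensitive group.

**23 to 22 to 21 (C14–C15).** The alkyne comes from aldehyde 22 by one-carbon homologation, and 22 comes from tetraol 21 by glycol cleavage. The original C15 is excised and a new one is brought in. This is accepted because the 14,15-diol is exactly what the ring C closure delivers, and the cleavage removes the surplus C14 oxygen at the same time.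

**21 to 20 (C6–O).** No reagent can pick C6 out of the methylene groups of 20, so this bond is assigned to a cytochrome P450. It is placed here because 20 has no alkene, aldehyde or enol ether, and because terminal alkynes such as 23 inactivate P450 enzymes. The step must deliver oxygen to the axial 6β position with retention.

**20 to 19 to 18 (O9–C13 bond of ring C, and C13).** Ring C is opened to epoxy triol 19, and 19 to the Z-alkene of triol 18. The tertiary 9α-hydroxyl attacks the tertiary epoxide carbon with inversion, so the epoxide face decides C13. A ketone-catalysed (Shi) epoxidation is preferred to a titanium–tartrate one. Triol 18 has two allylic hydroxyls that would direct a titanium catalyst to opposite faces and would first have to be told apart.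

**18 to 17 to 16 (C4–C5, C9–C10, C9–O; the key disconnection).** Dephosphorylation leads back to 17. Opening rings A and B along the biosynthetic path gives the achiral diphosphate 16. Two rings, three skeletal bonds and four stereocentres disappear. The forward step asks a class 2 diterpene cyclase of the peregrinol diphosphate synthase type to accept a substrate with one extra hydroxyl next to its diphosphate anchor.

**16 to 14, 13, 12 and 11 (C15–O–P, via 15).** The diphosphate is installed by displacement of allylic chloride 14. The C16 hydroxyl must be masked while C15 is activated, because a free cis-hydroxymethyl group would close onto C15. Acetate is chosen because ammonia removes it without harming an allylic diphosphate. The relay 11 to 12 to 13 to 14 swaps a silyl ether on C15 for an acetate on C16.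

**11 to 8 to 7 to 5 (C13–C16 and the alkene geometry; via 10 and 6, with 9).** The hydroxymethyl carbon is added as formaldehyde 9 to alkenyllithium 10, made from iodide 8. Iodide 7 comes from propargylic alcohol 5 by hydroalumination–iodination through alanate 6. That step fixes the chain trans to C15, the geometry the cyclase and the epoxidation both rely on.

**5 to 2 and 3 (C11–C12, via 4); 2 to 1.** The C19 enynol is cut between C11 and C12 into farnesyl bromide 2 and dianion 4 of but-2-yn-1-ol 3. Bromide 2 comes from farnesol 1. All three starting materials (1, 3, 9) are commercial, and the two E alkenes of 1 become the ring-forming alkenes of 16.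

## Roads not taken

**Alternative 1 (dehydrative Prins spirocyclisation).**
- Cut: C9–O and C9–C10, so that rings B and C form together around C9.
- Forward step: a strong Lewis or Brønsted acid condenses the C13 hydroxyl of the 9,10-seco hydroxy ketone A2 with its C9 ketone to a five-membered oxocarbenium ion. C10 of the tetrasubstituted ring A alkene attacks it, and loss of a proton from C6 gives the 15-nor spiro ether A1 with a C5=C6 alkene.
- Merits: the adjacent fully substituted carbons C9 and C10 and two rings are made in one step with ordinary reagents. The C5=C6 alkene is a chemical handle for the C6 oxygen (hydroboration from the α face, then oxidation and hydride reduction to the 6β alcohol). This is a real advantage over the chosen plan, which needs a second enzyme for C6.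
- Weak points: the facial course at C9 and C10 must be dictated by the C8 methyl and the distant C13 centre through a crowded transition state. C8 is α to the ketone and can epimerise in strong acid before closure. The silyl ether must survive that acid. A2 needs C8 and C13 made separately in enantiopure form. After the key step, C5–H, C6–O, two deprotections and the addition of C15 are still to come.
- Comparison: against the C6 handle, the chosen plan sets the creation of C5, C8, C9 and C10 in absolute form from an achiral chain in one step, and a shorter way to the cyclisation substrate.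

**Alternative 2 (Ramberg–Bäcklund contraction).**
- Cut: the C14=C15 bond of ring D, made last.
- Forward step: KOH on alumina with CBr2F2 halogenates the spiro 1,3-oxathiane 3,3-dioxide A4 next to sulfur. The α-sulfonyl carbanion closes an episulfone, and loss of SO2 contracts the six-membered ring to the dihydrofuran of A3. A3 has the structure of 24 and needs only acetylation.
- Merits: the enol ether is formed in a strongly basic medium, and either α-position of the sulfone leads to the same alkene. No terminal alkyne, photolysis or metal carbonyl is involved, so it is at least as safe as step 16.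
- Weak points: it is an end game only and says nothing about the decalin, C9, C6 or C13. A4 needs a C13 carbon bearing a CH2–S and a CH2–O arm. Assembling thioether, O,S-methylene bridge and sulfone costs more steps than the two that lead from 21 to 23.
- Comparison: as a ring D closure it is of equal standing and could be grafted onto the chosen route if step 16 failed. The chosen plan sets step economy against it, since the alkynol comes almost directly from the epoxide chemistry.

**Alternative 3 (hydrogen-atom-transfer radical closure).**
- Cut: C9–C10 alone.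
- Forward step: Fe(acac)3 and PhSiH3 transfer a hydrogen atom to C1 of the ring A alkene of the seco furanone A6. The tertiary C10 radical adds to C9, the β-carbon of the 3(2H)-furanone (6-exo), and the α-keto radical is reduced to give diketo lactone A5.
- Merits: a quaternary carbon and the spiro centre are joined in one step under conditions that tolerate ketones and lactones, and the fragments are convergent. A5 also carries chemical answers to the two problems the chosen plan solves least elegantly. The C6 ketone gives the 6β alcohol by hydride attack from the open α face. The 15,16-lactone gives ring D by reduction to the lactol and dehydration.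
- Weak points: C9 and C10 are set under substrate control in a radical addition whose sense (trans or cis ring fusion, α or β attack on the furanone) has no obvious bias. C5 is epimerisable next to the C6 ketone. The C12 ketone is not in the target and must be removed beside two other carbonyl groups. A6 needs three stereocentres made beforehand.
- Comparison: in functional-group logic at C6 and ring D this road is better. The chosen plan can only set against it that its four ring B stereocentres come from one enzyme-controlled step with no surplus oxygen to erase, at the price of depending on two enzymes.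

Key step: step 10

## Route

Step 1
Reactants: 1 (2E,6E)-farnesol
Product: 2 (2E,6E)-farnesyl bromide
Conditions: PBr3 (0.4 equiv), Et2O, −10 to 0 °C; used crude
Reagents that add atoms: phosphorus tribromide, BrP(Br)Br
Why: Bromination of a primary allylic alcohol through its phosphite ester is an SN2 displacement at low temperature, so no allylic transposition occurs and both E alkenes are kept.

Step 2
Reactants: 3 but-2-yn-1-ol; 2 (2E,6E)-farnesyl bromide
Product: 5 (6E,10E)-7,11,15-trimethylhexadeca-6,10,14-trien-2-yn-1-ol, via dilithiated but-2-yn-1-ol 4 (not isolated)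
Conditions: n-BuLi (1.0 equiv), then t-BuLi (1.05 equiv), THF, −78 to 0 °C; 2, −78 °C to rt; H2O
Reagents that add atoms: none
Why: Double deprotonation gives the O,C-dilithio propargyl anion 4, which is alkylated at its CH2 terminus by the primary allylic bromide (propargylic dianion alkylation, SN2). This forms C11–C12, and the alkyne is the latent C13=C14 alkene.

Step 3
Reactants: 5 (6E,10E)-7,11,15-trimethylhexadeca-6,10,14-trien-2-yn-1-ol
Product: 7 (2Z,6E,10E)-3-iodo-7,11,15-trimethylhexadeca-2,6,10,14-tetraen-1-ol, via cyclic alkenylalanate 6 (not isolated)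
Conditions: NaAlH2(OCH2CH2OMe)2 (1.6 equiv), THF, 0 °C to rt; then I2, −78 to 0 °C; aqueous work-up
Reagents that add atoms: iodine, II
Why: Alkoxide-directed trans-hydroalumination puts hydride on C14 and aluminium on C13 in the five-membered alanate 6. Iodine cleaves the C–Al bond with retention (hydroalumination–iodination of a propargylic alcohol), so iodine ends cis to CH2OH and the chain trans to it, the geometry needed for C13=C14.

Step 4
Reactants: 7 (2Z,6E,10E)-3-iodo-7,11,15-trimethylhexadeca-2,6,10,14-tetraen-1-ol
Product: 8 tert-butyl{[(2Z,6E,10E)-3-iodo-7,11,15-trimethylhexadeca-2,6,10,14-tetraen-1-yl]oxy}dimethylsilane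
Conditions: TBSCl, imidazole, CH2Cl2, 0 °C to rt
Reagents that add atoms: tert-butyldimethylsilyl chloride, CC(C)(C)[Si](C)(C)Cl
Why: Silylation of the primary alcohol lets the C15 oxygen survive t-BuLi and keeps it distinguishable from the C16 hydroxyl made next.

Step 5
Reactants: 8 tert-butyl{[(2Z,6E,10E)-3-iodo-7,11,15-trimethylhexadeca-2,6,10,14-tetraen-1-yl]oxy}dimethylsilane; 9 formaldehyde (as paraformaldehyde)
Product: 11 {(2Z,6E,10E)-1-[(tert-butyldimethylsilyl)oxy]-7,11,15-trimethylhexadeca-2,6,10,14-tetraen-3-yl}methanol, via alkenyllithium 10 (not isolated)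
Conditions: t-BuLi (2.1 equiv), Et2O, −78 °C; (CH2O)n, −78 °C to rt; H2O
Reagents that add atoms: none
Why: Iodine–lithium exchange keeps the alkene geometry (the second equivalent of t-BuLi destroys the tert-butyl iodide), and 1,2-addition of 10 to formaldehyde brings in C16 cis to C15.

Step 6
Reactants: 11 {(2Z,6E,10E)-1-[(tert-butyldimethylsilyl)oxy]-7,11,15-trimethylhexadeca-2,6,10,14-tetraen-3-yl}methanol
Product: 12 {(2Z,6E,10E)-1-[(tert-butyldimethylsilyl)oxy]-7,11,15-trimethylhexadeca-2,6,10,14-tetraen-3-yl}methyl acetate
Conditions: Ac2O, pyridine, DMAP (cat.), CH2Cl2, 0 °C to rt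
Reagents that add atoms: acetic anhydride, CC(=O)OC(C)=O
Why: Standard acylation. Acetate is chosen because it survives fluoride, chlorination and diphosphate displacement, and is removed at the end by ammonia, to which an allylic diphosphate is stable.

Step 7
Reactants: 12 {(2Z,6E,10E)-1-[(tert-butyldimethylsilyl)oxy]-7,11,15-trimethylhexadeca-2,6,10,14-tetraen-3-yl}methyl acetate
Product: 13 [(2Z,6E,10E)-1-hydroxy-7,11,15-trimethylhexadeca-2,6,10,14-tetraen-3-yl]methyl acetate
Conditions: Bu4NF, AcOH (1:1), THF, 0 °C to rt
Reagents that add atoms: none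
Why: Fluoride cleaves the Si–O bond, and buffering with acetic acid suppresses ester cleavage and 1,4-acetyl migration across the Z alkene.

Step 8
Reactants: 13 [(2Z,6E,10E)-1-hydroxy-7,11,15-trimethylhexadeca-2,6,10,14-tetraen-3-yl]methyl acetate
Product: 14 [(2Z,6E,10E)-1-chloro-7,11,15-trimethylhexadeca-2,6,10,14-tetraen-3-yl]methyl acetate
Conditions: NCS, Me2S, CH2Cl2, −40 to 0 °C
Reagents that add atoms: N-chlorosuccinimide, O=C1CCC(=O)N1Cl
Why: Under Corey–Kim conditions chloride displaces the alkoxysulfonium group at the primary carbon (SN2), without allylic transposition or alkene isomerisation. The ester is inert.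

Step 9
Reactants: 14 [(2Z,6E,10E)-1-chloro-7,11,15-trimethylhexadeca-2,6,10,14-tetraen-3-yl]methyl acetate
Product: 16 16-hydroxygeranylgeranyl diphosphate [(2Z,6E,10E)-3-(hydroxymethyl)-7,11,15-trimethylhexadeca-2,6,10,14-tetraen-1-yl diphosphate], via 16-acetoxygeranylgeranyl diphosphate 15 (not isolated)
Conditions: (n-Bu4N)3HP2O7 (2 equiv), MeCN, rt; then conc. aq. NH3, rt; cation exchange (NH4+ form), cellulose chromatography
Reagents that add atoms: tris(tetrabutylammonium) hydrogen diphosphate, CCCC[N+](CCCC)(CCCC)CCCC.CCCC[N+](CCCC)(CCCC)CCCC.CCCC[N+](CCCC)(CCCC)CCCC.OP(=O)([O-])OP(=O)([O-])[O-]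
Why: The diphosphate anion displaces the primary allylic chloride (SN2 diphosphorylation of an allylic halide), then ammonia removes the acetate while the base-stable diphosphate stays. The acetate is kept until the chloride is gone because a free cis-hydroxymethyl group would close onto C15.

Step 10
Reactants: 16 16-hydroxygeranylgeranyl diphosphate
Product: 17 16-hydroxyperegrinol diphosphate [(5S,8R,9R,10S,13Z)-9,16-dihydroxylabd-13-en-15-yl diphosphate]
Conditions: recombinant peregrinol diphosphate synthase (class 2 diterpene cyclase MvCPS1 of Marrubium vulgare, transit peptide removed), HEPES buffer pH 7.5, MgCl2 (0.1 mM), glycerol (10%), dithiothreitol, 30 °C; 17 kept in the buffer for step 11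
Reagents that add atoms: water, O
Why: The aspartic acid of the DXDD motif protonates C3 of the terminal alkene of the folded chain; C5 then bonds to C4 (ring A, 6-endo cation–alkene closure) and C9 to C10 (ring B, 6-endo), which leaves a tertiary cation at C8. The hydrogen on C9 moves suprafacially across the β face to C8 and an active-site water adds to C9 from the α face, anti to the departing hydride, before the oxonium ion loses a proton. The closest known reaction is the native one of this enzyme class, geranylgeranyl diphosphate to peregrinol diphosphate; 16 differs only by a hydroxyl on the methyl carbon next to the diphosphate anchor, more than eight bonds from the carbons that become cationic. C5 and C10 follow from anti addition across the E-configured C5=C10 alkene in a chair fold (trans fusion), C8 from the face on which the hydride arrives (8β-H, methyl α and equatorial) and C9 from the anti entry of water (9α-OH, side chain β); this outcome requires the C9–H bond to lie on the β face, parallel to the empty orbital on C8, when it migrates, which the enzyme's fold of ring B provides. The absolute sense of all four centres comes from the chiral active site, since 16 is achiral. The selectivity needed is in the termination, hydride shift and hydration at C9 instead of proton loss from the C8 cation or water capture at C8; in the substrate only the E geometry of the alkenes contributes, the rest is the placing of one water molecule by the enzyme, which no acid in a flask reproduces. The C13=C14 alkene, the allylic diphosphate and the C16 hydroxyl are spectators, because a class 2 cyclase does not ionise the diphosphate.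

Step 11
Reactants: 17 16-hydroxyperegrinol diphosphate
Product: 18 (5S,8R,9R,10S,13Z)-labd-13-ene-9,15,16-triol
Conditions: calf intestinal alkaline phosphatase added to the cyclase mixture, glycine buffer pH 9, 37 °C; EtOAc extraction
Reagents that add atoms: none
Why: Enzymatic hydrolysis of the diphosphate monoester cleaves P–O bonds only, so the C15–O bond, the Z alkene and the tertiary alcohol are untouched. The mild pH avoids the allylic ionisation an acidic hydrolysis would cause.

Step 12
Reactants: 18 (5S,8R,9R,10S,13Z)-labd-13-ene-9,15,16-triol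
Product: 20 (5S,8R,9R,10S,13R,14R)-9,13-epoxylabdane-14,15,16-triol, via 13,14-epoxide 19 (not isolated)
Conditions: D-fructose-derived Shi ketone (0.5 equiv), KHSO5 (as 2KHSO5·KHSO4·K2SO4), K2CO3, Bu4NHSO4, MeCN–CH2(OMe)2–aq. Na2B4O7 buffer (pH 10.5), 0 °C; extractive work-up; then CSA (0.1 equiv), CH2Cl2, 0 °C
Reagents that add atoms: potassium peroxymonosulfate, [K+].[O-]S(=O)(=O)OO
Why: The dioxirane from the D-fructose-derived ketone transfers oxygen through a spiro transition state (Shi epoxidation) to the alkene face that gives the (13S,14R)-epoxide 19; the face is fixed by the position of the olefinic hydrogen, not by the distant decalin. Acid then lets the axial 9α-hydroxyl open the epoxide at the tertiary carbon C13 (5-exo, inversion), which closes ring C and sets C13 as in the target (the label is 13R in 20 only because C14 outranks C16 at this stage). Attack at C14 (6-endo) is disfavoured by ring size and by the electron-poor secondary carbon.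

Step 13
Reactants: 20 (5S,8R,9R,10S,13R,14R)-9,13-epoxylabdane-14,15,16-triol
Product: 21 (5S,6R,8R,9R,10S,13R,14R)-9,13-epoxylabdane-6,14,15,16-tetraol
Conditions: resting cells of Saccharomyces cerevisiae co-expressing a CYP76-family diterpenoid 6β-hydroxylase (CYP76AH11 type, variant chosen by screening) and its NADPH–cytochrome P450 reductase, glucose, air, phosphate buffer pH 7.4, 30 °C
Reagents that add atoms: dioxygen, O=O
Why: This is a cytochrome P450 hydroxylation of an unactivated methylene: the haem iron–oxo species abstracts the axial 6β hydrogen and returns hydroxyl to the same face (retention), as enzymes of this family do at C6β of other labdane-type ethers. Site selectivity depends on how the enzyme binds 20 and has to be found by screening. 20 is the chosen substrate because it has no alkene, aldehyde, terminal alkyne (a P450 inactivator) or enol ether.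

Step 14
Reactants: 21 (5S,6R,8R,9R,10S,13R,14R)-9,13-epoxylabdane-6,14,15,16-tetraol
Product: 22 (5S,6R,8R,9R,10S,13R)-9,13-epoxy-6,16-dihydroxy-15-norlabdan-14-al
Conditions: NaIO4, THF–H2O (pH 7 phosphate buffer), 0 °C; used crude
Reagents that add atoms: none
Why: Periodate cleaves the only vicinal diol (C14–C15) through a cyclic periodate ester (Malaprade glycol cleavage). C15 leaves as formaldehyde, and the new aldehyde cannot epimerise because C13 is quaternary.

Step 15
Reactants: 22 (5S,6R,8R,9R,10S,13R)-9,13-epoxy-6,16-dihydroxy-15-norlabdan-14-al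
Product: 23 (5S,6R,8R,9R,10S,13S)-9,13-epoxylabd-14-yne-6,16-diol
Conditions: dimethyl (1-diazo-2-oxopropyl)phosphonate, K2CO3, MeOH, 0 °C to rt
Reagents that add atoms: dimethyl (1-diazo-2-oxopropyl)phosphonate, CC(=O)C(=[N+]=[N-])P(=O)(OC)OC
Why: In the Ohira–Bestmann homologation, methoxide releases dimethyl (diazomethyl)phosphonate, which olefinates the aldehyde to a diazoalkene; loss of N2 and a 1,2-hydrogen shift give the terminal alkyne with the new C15. C13 has no α-hydrogen, so its configuration is untouched.

Step 16
Reactants: 23 (5S,6R,8R,9R,10S,13S)-9,13-epoxylabd-14-yne-6,16-diol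
Product: 24 (5S,6R,8R,9R,10S,13S)-9,13;15,16-diepoxylabd-14-en-6-ol
Conditions: Mo(CO)6 (0.25 equiv), Et3N, Et2O, hν (350 nm), rt
Reagents that add atoms: none
Why: Photolysis of Mo(CO)6 in Et3N gives (Et3N)Mo(CO)5, which turns the terminal alkyne into a molybdenum vinylidene. The C16 hydroxyl adds to its electrophilic carbon C15, and protodemetalation gives the 2,3-dihydrofuran (alkynol endo cycloisomerisation). The medium stays basic, so the enol ether survives, and the 6β hydroxyl is too far away to compete.

Step 17
Reactants: 24 (5S,6R,8R,9R,10S,13S)-9,13;15,16-diepoxylabd-14-en-6-ol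
Product: 25 (5S,6R,8R,9R,10S,13S)-9,13;15,16-diepoxylabd-14-en-6-yl acetate (target)
Conditions: Ac2O, DMAP, Et3N, CH2Cl2, rt; chromatography on Et3N-deactivated silica
Reagents that add atoms: acetic anhydride, CC(=O)OC(C)=O
Why: DMAP-catalysed acylation makes the hindered axial 6β alcohol react, while the amine base keeps the enol ether from protonation. No stereocentre is touched.

## Compound list

1 | (2E,6E)-farnesol | CC(C)=CCC/C(C)=C/CC/C(C)=C/CO | starting material
2 | (2E,6E)-farnesyl bromide | CC(C)=CCC/C(C)=C/CC/C(C)=C/CBr | intermediate
3 | but-2-yn-1-ol | CC#CCO | starting material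
4 | dilithiated but-2-yn-1-ol (lithium 4-lithiobut-2-yn-1-olate) | [Li]CC#CCO[Li] | intermediate
5 | (6E,10E)-7,11,15-trimethylhexadeca-6,10,14-trien-2-yn-1-ol | CC(C)=CCC/C(C)=C/CC/C(C)=C/CCC#CCO | intermediate
6 | cyclic alkenylalanate, sodium 2,2-bis(2-methoxyethoxy)-3-[(3E,7E)-4,8,12-trimethyltrideca-3,7,11-trienyl]-2,5-dihydro-1,2-oxaluminol-2-uide | [Na+].COCCO[Al-]1(OCCOC)OCC=C1CC/C=C(C)/CC/C=C(C)/CCC=C(C)C | intermediate
7 | (2Z,6E,10E)-3-iodo-7,11,15-trimethylhexadeca-2,6,10,14-tetraen-1-ol | CC(C)=CCC/C(C)=C/CC/C(C)=C/CC/C(I)=C/CO | intermediate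
8 | tert-butyl{[(2Z,6E,10E)-3-iodo-7,11,15-trimethylhexadeca-2,6,10,14-tetraen-1-yl]oxy}dimethylsilane | CC(C)=CCC/C(C)=C/CC/C(C)=C/CC/C(I)=C/CO[Si](C)(C)C(C)(C)C | intermediate
9 | formaldehyde (used as paraformaldehyde) | C=O | starting material
10 | {(2E,6E,10E)-1-[(tert-butyldimethylsilyl)oxy]-7,11,15-trimethylhexadeca-2,6,10,14-tetraen-3-yl}lithium (lithium cis to C1) | CC(C)=CCC/C(C)=C/CC/C(C)=C/CC/C([Li])=C/CO[Si](C)(C)C(C)(C)C | intermediate
11 | {(2Z,6E,10E)-1-[(tert-butyldimethylsilyl)oxy]-7,11,15-trimethylhexadeca-2,6,10,14-tetraen-3-yl}methanol | CC(C)=CCC/C(C)=C/CC/C(C)=C/CC/C(CO)=C/CO[Si](C)(C)C(C)(C)C | intermediate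
12 | {(2Z,6E,10E)-1-[(tert-butyldimethylsilyl)oxy]-7,11,15-trimethylhexadeca-2,6,10,14-tetraen-3-yl}methyl acetate | CC(C)=CCC/C(C)=C/CC/C(C)=C/CC/C(COC(C)=O)=C/CO[Si](C)(C)C(C)(C)C | intermediate
13 | [(2Z,6E,10E)-1-hydroxy-7,11,15-trimethylhexadeca-2,6,10,14-tetraen-3-yl]methyl acetate | CC(C)=CCC/C(C)=C/CC/C(C)=C/CC/C(COC(C)=O)=C/CO | intermediate
14 | [(2Z,6E,10E)-1-chloro-7,11,15-trimethylhexadeca-2,6,10,14-tetraen-3-yl]methyl acetate | CC(C)=CCC/C(C)=C/CC/C(C)=C/CC/C(COC(C)=O)=C/CCl | intermediate
15 | 16-acetoxygeranylgeranyl diphosphate, (2Z,6E,10E)-3-(acetoxymethyl)-7,11,15-trimethylhexadeca-2,6,10,14-tetraen-1-yl diphosphate | CC(C)=CCC/C(C)=C/CC/C(C)=C/CC/C(COC(C)=O)=C/COP(=O)(O)OP(=O)(O)O | intermediate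
16 | 16-hydroxygeranylgeranyl diphosphate, (2Z,6E,10E)-3-(hydroxymethyl)-7,11,15-trimethylhexadeca-2,6,10,14-tetraen-1-yl diphosphate | CC(C)=CCC/C(C)=C/CC/C(C)=C/CC/C(CO)=C/COP(=O)(O)OP(=O)(O)O | intermediate
17 | 16-hydroxyperegrinol diphosphate, (5S,8R,9R,10S,13Z)-9,16-dihydroxylabd-13-en-15-yl diphosphate (9α-OH, 8α-methyl) | C1C[C@@H](C)[C@](O)(CC/C(CO)=C/COP(=O)(O)OP(=O)(O)O)[C@@]2(C)CCCC(C)(C)[C@H]12 | intermediate
18 | (5S,8R,9R,10S,13Z)-labd-13-ene-9,15,16-triol | C1C[C@@H](C)[C@](O)(CC/C(CO)=C/CO)[C@@]2(C)CCCC(C)(C)[C@H]12 | intermediate
19 | (5S,8R,9R,10S,13S,14R)-13,14-epoxylabdane-9,15,16-triol | C1C[C@@H](C)[C@](O)(CC[C@@]3(CO)O[C@@H]3CO)[C@@]2(C)CCCC(C)(C)[C@H]12 | intermediate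
20 | (5S,8R,9R,10S,13R,14R)-9,13-epoxylabdane-14,15,16-triol | C1C[C@@H](C)[C@]2(CC[C@@](CO)([C@H](O)CO)O2)[C@@]2(C)CCCC(C)(C)[C@H]12 | intermediate
21 | (5S,6R,8R,9R,10S,13R,14R)-9,13-epoxylabdane-6,14,15,16-tetraol (6β-OH) | O[C@@H]1C[C@@H](C)[C@]2(CC[C@@](CO)([C@H](O)CO)O2)[C@@]2(C)CCCC(C)(C)[C@H]12 | intermediate
22 | (5S,6R,8R,9R,10S,13R)-9,13-epoxy-6,16-dihydroxy-15-norlabdan-14-al | O[C@@H]1C[C@@H](C)[C@]2(CC[C@@](CO)(C=O)O2)[C@@]2(C)CCCC(C)(C)[C@H]12 | intermediate
23 | (5S,6R,8R,9R,10S,13S)-9,13-epoxylabd-14-yne-6,16-diol | O[C@@H]1C[C@@H](C)[C@]2(CC[C@@](CO)(C#C)O2)[C@@]2(C)CCCC(C)(C)[C@H]12 | intermediate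
24 | (5S,6R,8R,9R,10S,13S)-9,13;15,16-diepoxylabd-14-en-6-ol | O[C@@H]1C[C@@H](C)[C@]2(CC[C@@]3(C=COC3)O2)[C@@]2(C)CCCC(C)(C)[C@H]12 | intermediate
25 | (5S,6R,8R,9R,10S,13S)-9,13;15,16-diepoxylabd-14-en-6-yl acetate | CC(=O)O[C@@H]1C[C@@H](C)[C@]2(CC[C@@]3(C=COC3)O2)[C@@]2(C)CCCC(C)(C)[C@H]12 | target

## Step count and least certain steps

Total step count: 17. Longest linear sequence: 17 steps (1 to 25); 3 and 9 enter as building blocks in steps 2 and 5.

**Step 10 (key step).** The extra hydroxyl may change how the chain end sits at the diphosphate site, so binding or turnover may fail. The cascade may also end early, by proton loss from the C8 cation or water capture at C8, instead of running through the hydride shift. Apart from the enzyme, 16 may lose diphosphate in the magnesium-containing buffer by attack of its cis-hydroxymethyl group on C15.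
Fallback: this sets out from 7 and returns at 18, with the cyclase on its native substrate. Me2CuLi replaces the iodine of 7 by methyl with retention to give (2E,6E,10E)-geranylgeraniol F1. NCS/Me2S gives geranylgeranyl chloride F2, and (n-Bu4N)3HP2O7 gives geranylgeranyl diphosphate F3. The same cyclase converts F3 into peregrinol diphosphate F4 (its known reaction), and alkaline phosphatase gives peregrinol F5. The C16 oxygen is then introduced by the peregrinol 16-hydroxylase CYP76BK1 of Vitex agnus-castus expressed in yeast, which gives 18. The bonds and rings of the key step are unchanged.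

**Step 13.** The enzyme may oxidise other sites (C2, C3, C7 or the side-chain alcohols) or convert the polar triol poorly. No enzyme is yet known to be selective for this substrate.
Fallback: this sets out from 18 and returns at 21, moving the oxidation to the bicyclic stage and to another catalyst family. Variants of the self-sufficient bacterial P450 BM3, or a hydroxylating filamentous fungus, are screened on 18 for (13Z)-labd-13-ene-6β,9α,15,16-tetraol F6. The conditions of step 12 then give, through the (13S,14R)-epoxide F7, tetraol 21.

**Step 12.** The facial selectivity of the oxygen transfer may be low, because the two allylic hydroxyls can hydrogen-bond to the dioxirane and disturb the spiro arrangement. The protonated epoxide may also open at C14 or rearrange.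
Fallback: this sets out from 18 and returns at 20. A lipase with vinyl acetate acylates the less hindered C15 hydroxyl to give (13Z)-9α,16-dihydroxylabd-13-en-15-yl acetate F8. Sharpless epoxidation (Ti(OiPr)4, L-(+)-diethyl tartrate, t-BuOOH, CH2Cl2, −20 °C), now directed by the single free allylic hydroxyl at C16, gives the (13S,14R)-epoxy acetate F9. CSA closes ring C to give the 15-acetate of 20, F10, and K2CO3 in MeOH gives 20.

**Step 15.** The β-hydroxy aldehyde may lose formaldehyde by retro-aldol cleavage in carbonate/methanol, and hemiacetal formation may slow the olefination.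
Fallback: this sets out from 22 and returns at 23. TBSCl/imidazole silylates the primary hydroxyl to give the 16-TBS ether of 22, F11. PPh3/CBr4/Zn gives the 14,14-dibromoalkene F12 (Corey–Fuchs), n-BuLi at −78 °C gives the 16-TBS ether of 23, F13, and Bu4NF gives 23.

**Step 2.** The ambident dianion may be alkylated at its allenic position, and the bromide may react by SN2′ attack.
Fallback: this sets out from 2 and returns at 5. 3-Lithio-1-(trimethylsilyl)propyne is alkylated by 2 to give trimethyl[(5E,9E)-6,10,14-trimethylpentadeca-5,9,13-trien-1-yn-1-yl]silane F14. K2CO3 in MeOH gives the terminal alkyne (5E,9E)-6,10,14-trimethylpentadeca-5,9,13-trien-1-yne F15, and n-BuLi followed by paraformaldehyde gives 5.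

## Further compounds

F1 | step 10 | (2E,6E,10E)-geranylgeraniol | CC(C)=CCC/C(C)=C/CC/C(C)=C/CC/C(C)=C/CO
F2 | step 10 | (2E,6E,10E)-geranylgeranyl chloride | CC(C)=CCC/C(C)=C/CC/C(C)=C/CC/C(C)=C/CCl
F3 | step 10 | (2E,6E,10E)-geranylgeranyl diphosphate | CC(C)=CCC/C(C)=C/CC/C(C)=C/CC/C(C)=C/COP(=O)(O)OP(=O)(O)O
F4 | step 10 | peregrinol diphosphate, (5S,8R,9R,10S,13E)-9-hydroxylabd-13-en-15-yl diphosphate | C1C[C@@H](C)[C@](O)(CC/C(C)=C/COP(=O)(O)OP(=O)(O)O)[C@@]2(C)CCCC(C)(C)[C@H]12
F5 | step 10 | peregrinol, (5S,8R,9R,10S,13E)-labd-13-ene-9,15-diol | C1C[C@@H](C)[C@](O)(CC/C(C)=C/CO)[C@@]2(C)CCCC(C)(C)[C@H]12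
F6 | step 13 | (5S,6R,8R,9R,10S,13Z)-labd-13-ene-6,9,15,16-tetraol | O[C@@H]1C[C@@H](C)[C@](O)(CC/C(CO)=C/CO)[C@@]2(C)CCCC(C)(C)[C@H]12
F7 | step 13 | (5S,6R,8R,9R,10S,13S,14R)-13,14-epoxylabdane-6,9,15,16-tetraol | O[C@@H]1C[C@@H](C)[C@](O)(CC[C@@]3(CO)O[C@@H]3CO)[C@@]2(C)CCCC(C)(C)[C@H]12
F8 | step 12 | (5S,8R,9R,10S,13Z)-9,16-dihydroxylabd-13-en-15-yl acetate | C1C[C@@H](C)[C@](O)(CC/C(CO)=C/COC(C)=O)[C@@]2(C)CCCC(C)(C)[C@H]12
F9 | step 12 | (5S,8R,9R,10S,13S,14R)-13,14-epoxy-9,16-dihydroxylabdan-15-yl acetate | C1C[C@@H](C)[C@](O)(CC[C@@]3(CO)O[C@@H]3COC(C)=O)[C@@]2(C)CCCC(C)(C)[C@H]12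
F10 | step 12 | (5S,8R,9R,10S,13R,14R)-9,13-epoxy-14,16-dihydroxylabdan-15-yl acetate | C1C[C@@H](C)[C@]2(CC[C@@](CO)([C@H](O)COC(C)=O)O2)[C@@]2(C)CCCC(C)(C)[C@H]12
F11 | step 15 | (5S,6R,8R,9R,10S,13R)-16-[(tert-butyldimethylsilyl)oxy]-9,13-epoxy-6-hydroxy-15-norlabdan-14-al | O[C@@H]1C[C@@H](C)[C@]2(CC[C@@](CO[Si](C)(C)C(C)(C)C)(C=O)O2)[C@@]2(C)CCCC(C)(C)[C@H]12
F12 | step 15 | 1,1-dibromoalkene from F11 (C14=CBr2, 16-OTBS, 6β-OH) | O[C@@H]1C[C@@H](C)[C@]2(CC[C@@](CO[Si](C)(C)C(C)(C)C)(C=C(Br)Br)O2)[C@@]2(C)CCCC(C)(C)[C@H]12
F13 | step 15 | (5S,6R,8R,9R,10S,13S)-16-[(tert-butyldimethylsilyl)oxy]-9,13-epoxylabd-14-yn-6-ol | O[C@@H]1C[C@@H](C)[C@]2(CC[C@@](CO[Si](C)(C)C(C)(C)C)(C#C)O2)[C@@]2(C)CCCC(C)(C)[C@H]12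
F14 | step 2 | trimethyl[(5E,9E)-6,10,14-trimethylpentadeca-5,9,13-trien-1-yn-1-yl]silane | CC(C)=CCC/C(C)=C/CC/C(C)=C/CCC#C[Si](C)(C)C
F15 | step 2 | (5E,9E)-6,10,14-trimethylpentadeca-5,9,13-trien-1-yne | CC(C)=CCC/C(C)=C/CC/C(C)=C/CCC#C
A1 | alternative 1 | 14-benzyloxy-16-(tert-butyldiphenylsilyloxy)-9α,13-epoxy-15-norlabd-5-ene | C=1C[C@@H](C)[C@]2(CC[C@@](CO[Si](c3ccccc3)(c3ccccc3)C(C)(C)C)(COCc3ccccc3)O2)[C@@]2(C)CCCC(C)(C)C=12
A2 | alternative 1 | 14-benzyloxy-16-(tert-butyldiphenylsilyloxy)-13-hydroxy-15-nor-9,10-secolabd-5(10)-en-9-one | CC1=C(CC[C@@H](C)C(=O)CC[C@@](CO[Si](c2ccccc2)(c2ccccc2)C(C)(C)C)(COCc2ccccc2)O)C(C)(C)CCC1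
A3 | alternative 2 | 6β-hydroxy-9α,13;15,16-diepoxylabd-14-ene (same structure as 24) | O[C@@H]1C[C@@H](C)[C@]2(CC[C@@]3(C=COC3)O2)[C@@]2(C)CCCC(C)(C)[C@H]12
A4 | alternative 2 | spiro 1,3-oxathiane 3,3-dioxide (ring D of 24 with SO2 inserted between C14 and C15, 6β-OH free) | O[C@@H]1C[C@@H](C)[C@]2(CC[C@@]3(CS(=O)(=O)COC3)O2)[C@@]2(C)CCCC(C)(C)[C@H]12
A5 | alternative 3 | 6,12-dioxo-9α,13-epoxylabdan-15,16-olide | O=C1C[C@@H](C)[C@]2(CC(=O)[C@@]3(CC(=O)OC3)O2)[C@@]2(C)CCCC(C)(C)[C@H]12
A6 | alternative 3 | 6,12-dioxo-9,13-epoxy-9,10-secolabda-1(10),9(11)-dien-15,16-olide | CC1=CCCC(C)(C)[C@@H]1C(=O)C[C@@H](C)C1=CC(=O)[C@@]2(CC(=O)OC2)O1
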